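**Numbering used throughout.** 1 syringaldehyde; 2 its MOM ether; 3 Z-cinnamate; 4 Z-allylic alcohol; 5 Z-allylic trityl ether; 6 cis-epoxide; 7 4-fluoro-3-hydroxybenzaldehyde; 8 ring-opened fluoro alcohol (not isolated); 9 benzodioxane aldehyde; 10 protected enal; 11 target. Atom labels: C7 carries ring A and Oa; C8 carries C9 (the CH2OH carbon) and Ob; ring B is the benzo ring.

## Analysis of the target

Compound 11 is a 2,3-dihydro-1,4-benzodioxine: a dioxane ring fused to ring B, with the 4-hydroxy-3,5-dimethoxyphenyl ring A on C7 and a hydroxymethyl group on C8. Ring B also carries an (E)-propenal chain. C7 and C8 are the only stereocentres, both S, and their substituents are trans on the dioxane ring. The fusion is unsymmetrical: Oa sits on the ring B carbon meta to the chain and Ob on the carbon para to it. The isomer with the two oxygens exchanged is the usual by-product of catechol-based or oxidative-coupling assemblies. The sensitive groups are the enal, the free phenol, and the C7–Oa bond, a p-hydroxybenzylic aryl ether that can ionise under acid with loss of the C7 configuration. The difficulty is that fusion regiochemistry, trans geometry and absolute configuration must all be decided together, preferably without a carbonyl next to C8. The strategy rests on two facts: the ring B carbon bearing Ob is para to a formyl group once the chain is traced back to an aldehyde, so it can be an SNAr site, and C7 is benzylic, so it can be the electrophilic end of an epoxide.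

## Retrosynthetic reasoning

**11 to 10 (protecting groups).** The ring A phenol is masked as a MOM ether and O9 as a trityl ether, both removable in one mild acidic step. The phenol must be masked so that only one phenoxide is present in the key step. O9 must be masked so that it cannot compete for ring closure. A silyl ether on O9 was considered and set aside: the key step creates an alkoxide on C8 directly beside O9 and releases one equivalent of fluoride, so a silyl group would be open to 1,2-oxygen-to-oxygen migration and to cleavage. The trityl ether does neither and should give crystalline intermediates.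

**10 to 9 (enal C=C bond).** The Cα=Cβ bond of the enal is cut by a Wittig two-carbon homologation. This leaves a formyl group on ring B para to Ob, which is exactly the activating group the key step needs. The forward reaction must be E-selective and leave both acid-labile ethers alone.

**9 to 6 + 7 (key disconnection).** The Oa–C7 bond and the Ob–aryl bond are cut, giving cis-epoxide 6 and fluorophenol 7. The polarity is reversed relative to a catechol alkylation: ring B supplies one nucleophilic oxygen (Oa, as the phenoxide of 7) and one electrophilic carbon (the C–F carbon), and the C7–C8 unit supplies the opposite pair. The fusion regiochemistry is therefore fixed by where fluorine sits in 7. The relative configuration is fixed by the epoxide geometry: one inversion at C7 of a cis-epoxide gives the trans product, with C8 untouched. The forward reaction has to open 6 at the benzylic carbon and then close the ring by displacement of the halide.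

**6 to 5 (epoxide oxygen).** The epoxide oxygen is removed to give Z-alkene 5. The absolute configuration enters here under catalyst control, by a Jacobsen–Katsuki epoxidation of a cis-disubstituted aryl alkene. The epoxidation has to be face-selective and must not leak to the trans-epoxide.

**5 to 1 (C7=C8 bond).** Ether 5 comes from alcohol 4, which comes from ester 3 by reduction. The C7=C8 bond of 3 is cut by a Z-selective Still–Gennari olefination of aldehyde 2, the MOM ether of 1. All three carbons C7–C9 and ring A are thus bought in 1 plus one olefination reagent.

## Alternatives that were turned down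

**Alternative 1: oxetane by photocycloaddition, then ring expansion.**
- Disconnection: C7–C8 and O–C9 are cut, so the C7–C9 unit is an oxetane that later expands to the dioxane.
- Forward key step: irradiation of O-acetylsyringaldehyde A1 with aryl vinyl ether A2 (Paternò–Büchi) to give 2-aryl-3-aryloxyoxetane A3. After deacetylation, the ring B phenol opens the oxetane at C7 and releases O9.
- For: it is more convergent than the chosen route. It makes the C7–C8 bond from two aromatic pieces, fixes the fusion regiochemistry by the substitution of A2, and delivers O9 unprotected. On step count to the key intermediate it is stronger.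
- Against: the C8 configuration of A3 would have to arise in a triplet 1,4-biradical cycloaddition, for which no dependable enantioselective version exists with an acyclic aryl vinyl ether. Regioisomeric and cis/trans oxetanes are expected from the same biradical. The aryl acetates are open to photo-Fries rearrangement. The ring expansion must then pass through a C7 cation to reach the trans product.
- Comparison: the chosen route is longer before its key step, but it sets the absolute configuration by an established catalytic epoxidation and passes it on stereospecifically.

**Alternative 2: ring B by alkyne cyclotrimerisation.**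
- Disconnection: ring B is cut into three alkynes, and the dioxane closes as the arene forms.
- Forward key step: bis(ynol ether) A4 and 3,3-diethoxyprop-1-yne A5 cotrimerise under Cp*RuCl(cod) to give benzodioxane A6.
- For: both stereocentres would be set by asymmetric dihydroxylation of an E-alkene before any ring exists. That is a more dependable source of configuration than epoxidation of a Z-alkene, and no substitution at a stereocentre is needed. On these two points it is stronger.
- Against: ynol ethers of secondary and benzylic alcohols are hard to make and thermally fragile (retro-ene loss of ketene), and A4 needs two different ones on neighbouring oxygens. The position of the acetal in A6 depends on a trimethylsilyl marker that must later be removed from an electron-rich ring. The end game (desilylation, acetal hydrolysis, homologation, deprotection) makes the route roughly twice as long.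
- Comparison: the chosen route buys ring B complete, takes its regiochemistry from the position of one fluorine, and is far shorter.

**Alternative 3: carbon insertion into a benzodioxole.**
- Disconnection: Ob–C8 and C7–C8 are cut, so C8 is inserted into the acetal C–O bond of a five-membered ring.
- Forward key step: a chiral copper carbene from tert-butyl diazoacetate A8 (CuOTf with a bisoxazoline) adds to Ob of 2-aryl-1,3-benzodioxole A7. The oxonium ylide then undergoes a [1,2]-shift of C7 to give ester A9.
- For: A7 comes from one acetalisation, and a single catalytic step would form two bonds, the dioxane ring and both stereocentres. As a conceptual assembly it is the shortest of all.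
- Against: selection of Ob over Oa rests on a small electronic bias from the remote silyloxy group. The [1,2]-shift of an acetal-derived ylide passes through a dissociated oxocarbenium/enolate or radical pair, so trans/cis and enantiocontrol at two centres rest on recombination. The carbene can also attack the electron-rich arenes. A9 has a carbonyl next to C8, which makes that centre epimerisable. The ester must still be reduced, the silyloxy group converted into the enal chain by cross-coupling, and the benzyl ether removed without hydrogenating the enal.
- Comparison: in the chosen route each selectivity has its own understood control element, neither stereocentre is ever next to a carbonyl, and ring B already carries the aldehyde that becomes the chain.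

Key step: step 6

**Remark on the chemistry.** The sense of induction in step 5 is assigned by analogy with cis-β-methylstyrene and cis-cinnamate esters, where the (R,R)-manganese salen chloride gives the benzylic carbon with R configuration. If the first batch shows the opposite sense, the (S,S)-catalyst is used instead.

## Route

Step 1
Reactants: 1 syringaldehyde
Product: 2 3,5-dimethoxy-4-(methoxymethoxy)benzaldehyde
Conditions: MOMCl, i-Pr2NEt, CH2Cl2, 0 °C → rt
Reagents that add atoms: chloromethyl methyl ether, COCCl
Why: O-alkylation of a phenol with an α-chloro ether (MOM protection); the flanked phenol is hindered but acidic enough to react with this reactive electrophile.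

Step 2
Reactants: 2 3,5-dimethoxy-4-(methoxymethoxy)benzaldehyde
Product: 3 methyl (Z)-3-[3,5-dimethoxy-4-(methoxymethoxy)phenyl]prop-2-enoate
Conditions: (CF3CH2O)2P(O)CH2CO2Me, KN(SiMe3)2, 18-crown-6, THF, −78 °C
Reagents that add atoms: methyl bis(2,2,2-trifluoroethyl)phosphonoacetate, COC(=O)CP(=O)(OCC(F)(F)F)OCC(F)(F)F
Why: Still–Gennari olefination; the electron-poor phosphonate and the dissociated potassium counter-ion make elimination from the kinetic adduct fast, which should give the Z-enoate from an aromatic aldehyde. The product is handled away from light to avoid Z-to-E isomerisation.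

Step 3
Reactants: 3 methyl (Z)-3-[3,5-dimethoxy-4-(methoxymethoxy)phenyl]prop-2-enoate
Product: 4 (Z)-3-[3,5-dimethoxy-4-(methoxymethoxy)phenyl]prop-2-en-1-ol
Conditions: i-Bu2AlH (2.5 equiv), CH2Cl2, −78 °C; aq potassium sodium tartrate
Reagents that add atoms: none
Why: 1,2-reduction of an enoate to the allylic alcohol by an aluminium hydride; the alkene geometry is not touched and the MOM ether is inert.

Step 4
Reactants: 4 (Z)-3-[3,5-dimethoxy-4-(methoxymethoxy)phenyl]prop-2-en-1-ol
Product: 5 1,3-dimethoxy-2-(methoxymethoxy)-5-[(Z)-3-(trityloxy)prop-1-en-1-yl]benzene
Conditions: TrCl, Et3N, DMAP (cat.), CH2Cl2, rt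
Reagents that add atoms: trityl chloride, ClC(c1ccccc1)(c1ccccc1)c1ccccc1
Why: Tritylation of a primary alcohol under basic conditions, which avoids any allylic cation and hence any Z-to-E isomerisation.

Step 5
Reactants: 5 1,3-dimethoxy-2-(methoxymethoxy)-5-[(Z)-3-(trityloxy)prop-1-en-1-yl]benzene
Product: 6 (2S,3R)-3-[3,5-dimethoxy-4-(methoxymethoxy)phenyl]-2-[(trityloxy)methyl]oxirane (cis)
Conditions: (R,R)-N,N'-bis(3,5-di-tert-butylsalicylidene)-1,2-cyclohexanediaminomanganese chloride (5 mol %), 4-phenylpyridine N-oxide, aq NaOCl (pH 11.3), CH2Cl2, 0 °C
Reagents that add atoms: sodium hypochlorite, [Na+].[O-]Cl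
Why: Jacobsen–Katsuki epoxidation; cis-disubstituted aryl alkenes are the best substrate class, and the chiral salen ligand selects the alkene face so that C7 should become R and C8 S. The 4-oxygen of ring A is twisted out of conjugation by its two methoxy neighbours, which tempers the acid lability of the epoxide; it is purified on base-washed silica and recrystallised to raise the enantiomeric purity.

Step 6
Reactants: 6 (2S,3R)-3-[3,5-dimethoxy-4-(methoxymethoxy)phenyl]-2-[(trityloxy)methyl]oxirane; 7 4-fluoro-3-hydroxybenzaldehyde
Product: 9 (2S,3S)-3-[3,5-dimethoxy-4-(methoxymethoxy)phenyl]-2-[(trityloxy)methyl]-2,3-dihydro-1,4-benzodioxine-6-carbaldehyde, via ring-opened fluoro alcohol 8 (not isolated)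
Conditions: Cs2CO3 (1.5 equiv), DMF, 80 °C, then 110 °C
Reagents that add atoms: none
Why: The cesium phenoxide of 7 attacks C7 of 6 anti to the epoxide oxygen (SN2, inversion, C7 goes from R to S) and gives the alkoxide of 8, in which C8 keeps its oxygen and its configuration, so the cis-epoxide geometry translates directly into the 7,8-trans product. C7 is preferred over C8 because the transition state is benzylic and because SN2 at C8 is retarded by the adjacent C9–O dipole; both carbons are secondary, so sterics do not oppose this. The C8 alkoxide then adds to the fluorine-bearing carbon of ring B, ortho to the new ether and para to the formyl group, and the Meisenheimer complex loses fluoride; this is a 6-exo-trig addition–elimination that closes the dioxane ring. The closest known reaction type is base-mediated opening of epoxides by 2-halophenols followed by intramolecular SNAr to 1,4-benzodioxanes, together with C3-selective opening of 3-arylglycidyl ethers by phenoxides. The order of events is set electronically: in the phenoxide of 7 the oxido group ortho to fluorine switches SNAr off, and only after O-alkylation does the para-formyl group activate the C–F bond. The fusion regiochemistry (Ob para to the formyl group) follows from the position of fluorine in 7 and needs no further control. Using 6 in slight excess and raising the temperature only once 7 is consumed should keep free phenoxide from displacing fluoride of 8 intermolecularly. The trityl and MOM ethers are inert to carbonate, alkoxide and fluoride.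

Step 7
Reactants: 9 (2S,3S)-3-[3,5-dimethoxy-4-(methoxymethoxy)phenyl]-2-[(trityloxy)methyl]-2,3-dihydro-1,4-benzodioxine-6-carbaldehyde
Product: 10 (E)-3-{(2S,3S)-3-[3,5-dimethoxy-4-(methoxymethoxy)phenyl]-2-[(trityloxy)methyl]-2,3-dihydro-1,4-benzodioxin-6-yl}prop-2-enal
Conditions: Ph3P=CHCHO (1.3 equiv), toluene, 100 °C
Reagents that add atoms: (triphenylphosphoranylidene)acetaldehyde, O=CC=P(c1ccccc1)(c1ccccc1)c1ccccc1
Why: Wittig reaction of a stabilised ylide with an aromatic aldehyde, which should give the E-enal under thermodynamic control of the oxaphosphetane; neutral conditions leave both stereocentres and both ethers untouched.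

Step 8
Reactants: 10 (E)-3-{(2S,3S)-3-[3,5-dimethoxy-4-(methoxymethoxy)phenyl]-2-[(trityloxy)methyl]-2,3-dihydro-1,4-benzodioxin-6-yl}prop-2-enal
Product: 11 (E)-3-[(2S,3S)-3-(4-hydroxy-3,5-dimethoxyphenyl)-2-(hydroxymethyl)-2,3-dihydro-1,4-benzodioxin-6-yl]prop-2-enal
Conditions: 2 M aq HCl, THF, 40 °C
Reagents that add atoms: none
Why: Acid hydrolysis of the trityl ether (via the trityl cation, trapped by water) and of the aryl MOM acetal in one operation; an alcohol-free medium avoids acetal formation at the enal, and the mild acid should leave the C7–Oa bond intact.

## Compound list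

1 | syringaldehyde (4-hydroxy-3,5-dimethoxybenzaldehyde) | COc1cc(C=O)cc(OC)c1O | starting material
2 | 3,5-dimethoxy-4-(methoxymethoxy)benzaldehyde | COCOc1c(OC)cc(C=O)cc1OC | intermediate
3 | methyl (Z)-3-[3,5-dimethoxy-4-(methoxymethoxy)phenyl]prop-2-enoate | COC(=O)/C=C\c1cc(OC)c(OCOC)c(OC)c1 | intermediate
4 | (Z)-3-[3,5-dimethoxy-4-(methoxymethoxy)phenyl]prop-2-en-1-ol | OC/C=C\c1cc(OC)c(OCOC)c(OC)c1 | intermediate
5 | 1,3-dimethoxy-2-(methoxymethoxy)-5-[(Z)-3-(trityloxy)prop-1-en-1-yl]benzene | COCOc1c(OC)cc(/C=C\COC(c2ccccc2)(c2ccccc2)c2ccccc2)cc1OC | intermediate
6 | (2S,3R)-3-[3,5-dimethoxy-4-(methoxymethoxy)phenyl]-2-[(trityloxy)methyl]oxirane | COc1cc([C@H]2O[C@H]2COC(c3ccccc3)(c3ccccc3)c3ccccc3)cc(OC)c1OCOC | intermediate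
7 | 4-fluoro-3-hydroxybenzaldehyde | O=Cc1ccc(F)c(O)c1 | starting material
8 | 4-fluoro-3-{(1S,2S)-1-[3,5-dimethoxy-4-(methoxymethoxy)phenyl]-2-hydroxy-3-(trityloxy)propoxy}benzaldehyde | COc1cc([C@H](Oc2cc(C=O)ccc2F)[C@@H](O)COC(c2ccccc2)(c2ccccc2)c2ccccc2)cc(OC)c1OCOC | intermediate
9 | (2S,3S)-3-[3,5-dimethoxy-4-(methoxymethoxy)phenyl]-2-[(trityloxy)methyl]-2,3-dihydro-1,4-benzodioxine-6-carbaldehyde | COc1cc([C@@H]2Oc3cc(C=O)ccc3O[C@H]2COC(c4ccccc4)(c4ccccc4)c4ccccc4)cc(OC)c1OCOC | intermediate
10 | (E)-3-{(2S,3S)-3-[3,5-dimethoxy-4-(methoxymethoxy)phenyl]-2-[(trityloxy)methyl]-2,3-dihydro-1,4-benzodioxin-6-yl}prop-2-enal | COc1cc([C@@H]2Oc3cc(/C=C/C=O)ccc3O[C@H]2COC(c4ccccc4)(c4ccccc4)c4ccccc4)cc(OC)c1OCOC | intermediate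
11 | (E)-3-[(2S,3S)-3-(4-hydroxy-3,5-dimethoxyphenyl)-2-(hydroxymethyl)-2,3-dihydro-1,4-benzodioxin-6-yl]prop-2-enal | COc1cc([C@@H]2Oc3cc(/C=C/C=O)ccc3O[C@H]2CO)cc(OC)c1O | target

## Step count and least certain steps

Total: 8 steps. Longest linear sequence: 8 steps (1 to 11); 7 enters at step 6.

**Step 6 (key step).** The most likely failure is that ring closure loses to intermolecular chemistry. Opening of the hindered cis-epoxide is slow, so phenoxide and the activated fluoroarene 8 coexist at high temperature, and displacement of fluoride by phenoxide or slow decay of the aldehyde can overtake cyclisation. A lesser risk is partial attack at C8, which would give the regioisomeric benzodioxane. The fallback separates the two events and closes the ring by metal catalysis instead of SNAr. Starting from 6, the epoxide is opened with 4-bromo-3-hydroxybenzaldehyde F1 (Cs2CO3, DMF, 80 °C) to give 4-bromo-3-{(1S,2S)-1-[3,5-dimethoxy-4-(methoxymethoxy)phenyl]-2-hydroxy-3-(trityloxy)propoxy}benzaldehyde F2. The bromoarene cannot undergo SNAr at that temperature, so F2 is isolated. Intramolecular C–O coupling (Pd(OAc)2, 2-(di-tert-butylphosphino)-1,1'-binaphthyl, Cs2CO3, toluene, 80 °C; oxidative addition of zerovalent palladium into the C–Br bond, then alkoxide reductive elimination) returns to the route at 9.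

**Step 5.** The stepwise radical character of the manganese-oxo transfer may cause partial cis-to-trans leakage, which the electron-rich ring A favours, and the enantioselectivity may be insufficient. The epoxide may also open during isolation. The fallback uses a concerted, hydroxyl-directed oxygen transfer. Starting from 4, Sharpless epoxidation (Ti(Oi-Pr)4, L-(+)-diisopropyl tartrate, t-BuOOH, 4 Å molecular sieves, CH2Cl2, −20 °C) should give [(2S,3R)-3-[3,5-dimethoxy-4-(methoxymethoxy)phenyl]oxiran-2-yl]methanol F3. Tritylation (TrCl, Et3N, DMAP) returns to the route at 6. Z-allylic alcohols react slowly in this epoxidation, so recrystallisation of 6 remains the means of upgrading.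

**Step 7.** The product enal is itself an aldehyde and may be olefinated again to a dienal, while the electron-rich aldehyde 9 reacts sluggishly. The fallback uses a masked ylide that cannot over-react. Starting from 9, Wittig reaction with (1,3-dioxolan-2-ylmethyl)triphenylphosphonium bromide and t-BuOK in THF gives 2-{2-[(2S,3S)-3-[3,5-dimethoxy-4-(methoxymethoxy)phenyl]-2-[(trityloxy)methyl]-2,3-dihydro-1,4-benzodioxin-6-yl]ethenyl}-1,3-dioxolane F4 as an E/Z mixture. Treatment with 2 M aq HCl in THF hydrolyses the acetal, equilibrates the enal to E and removes the trityl and MOM groups in the same flask, returning to the route at 11.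

**Step 8.** The enal may suffer hydration, chloride addition or oligomerisation under the acid needed for the aryl MOM ether, and the trityl cation may re-alkylate ring A. Once the phenol is free, ionisation of the C7–Oa bond is a further risk. The fallback removes the protecting groups before the enal exists. Starting from 9, the same aqueous acid gives (2S,3S)-3-(4-hydroxy-3,5-dimethoxyphenyl)-2-(hydroxymethyl)-2,3-dihydro-1,4-benzodioxine-6-carbaldehyde F5. Wittig reaction of F5 with Ph3P=CHCHO in toluene tolerates the free hydroxyl groups, because the phenol is on ring A and not conjugated to the reacting aldehyde, and returns to the route at 11.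

## Further compounds

F1 | step 6 | 4-bromo-3-hydroxybenzaldehyde | O=Cc1ccc(Br)c(O)c1
F2 | step 6 | 4-bromo-3-{(1S,2S)-1-[3,5-dimethoxy-4-(methoxymethoxy)phenyl]-2-hydroxy-3-(trityloxy)propoxy}benzaldehyde | COc1cc([C@H](Oc2cc(C=O)ccc2Br)[C@@H](O)COC(c2ccccc2)(c2ccccc2)c2ccccc2)cc(OC)c1OCOC
F3 | step 5 | [(2S,3R)-3-[3,5-dimethoxy-4-(methoxymethoxy)phenyl]oxiran-2-yl]methanol | COc1cc([C@H]2O[C@H]2CO)cc(OC)c1OCOC
F4 | step 7 | 2-{2-[(2S,3S)-3-[3,5-dimethoxy-4-(methoxymethoxy)phenyl]-2-[(trityloxy)methyl]-2,3-dihydro-1,4-benzodioxin-6-yl]ethenyl}-1,3-dioxolane (E/Z mixture) | COc1cc([C@@H]2Oc3cc(C=CC4OCCO4)ccc3O[C@H]2COC(c5ccccc5)(c5ccccc5)c5ccccc5)cc(OC)c1OCOC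
F5 | step 8 | (2S,3S)-3-(4-hydroxy-3,5-dimethoxyphenyl)-2-(hydroxymethyl)-2,3-dihydro-1,4-benzodioxine-6-carbaldehyde | COc1cc([C@@H]2Oc3cc(C=O)ccc3O[C@H]2CO)cc(OC)c1O
A1 | alternative 1 | 4-formyl-2,6-dimethoxyphenyl acetate | COc1cc(C=O)cc(OC)c1OC(C)=O
A2 | alternative 1 | 5-(1,3-dioxolan-2-yl)-2-(ethenyloxy)phenyl acetate | C=COc1ccc(C2OCCO2)cc1OC(C)=O
A3 | alternative 1 | 4-{(3S)-3-[2-acetoxy-4-(1,3-dioxolan-2-yl)phenoxy]oxetan-2-yl}-2,6-dimethoxyphenyl acetate (C2 of the oxetane either epimer) | COc1cc(C2OC[C@@H]2Oc3ccc(C4OCCO4)cc3OC(C)=O)cc(OC)c1OC(C)=O
A4 | alternative 2 | (1S,2S)-1-[4-(benzyloxy)-3,5-dimethoxyphenyl]-3-[(tert-butyldimethylsilyl)oxy]-1-(ethynyloxy)-2-{[(trimethylsilyl)ethynyl]oxy}propane | COc1cc([C@H](OC#C)[C@@H](OC#C[Si](C)(C)C)CO[Si](C)(C)C(C)(C)C)cc(OC)c1OCc1ccccc1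
A5 | alternative 2 | 3,3-diethoxyprop-1-yne | C#CC(OCC)OCC
A6 | alternative 2 | tert-butyl{[(2S,3S)-3-[4-(benzyloxy)-3,5-dimethoxyphenyl]-6-(diethoxymethyl)-8-(trimethylsilyl)-2,3-dihydro-1,4-benzodioxin-2-yl]methoxy}dimethylsilane | COc1cc([C@@H]2Oc3cc(C(OCC)OCC)cc([Si](C)(C)C)c3O[C@H]2CO[Si](C)(C)C(C)(C)C)cc(OC)c1OCc1ccccc1
A7 | alternative 3 | {[2-(4-benzyloxy-3,5-dimethoxyphenyl)-1,3-benzodioxol-5-yl]oxy}triisopropylsilane (racemic at C2) | COc1cc(C2Oc3ccc(O[Si](C(C)C)(C(C)C)C(C)C)cc3O2)cc(OC)c1OCc1ccccc1
A8 | alternative 3 | tert-butyl diazoacetate | CC(C)(C)OC(=O)C=[N+]=[N-]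
A9 | alternative 3 | tert-butyl (2R,3S)-3-[4-(benzyloxy)-3,5-dimethoxyphenyl]-6-[(triisopropylsilyl)oxy]-2,3-dihydro-1,4-benzodioxine-2-carboxylate (trans) | COc1cc([C@@H]2Oc3cc(O[Si](C(C)C)(C(C)C)C(C)C)ccc3O[C@H]2C(=O)OC(C)(C)C)cc(OC)c1OCc1ccccc1
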